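The tetrahydropyran and the cis-fused γ-lactone share one 3-alkoxypropanoate unit, O9–C13H2–C11H–C12(=O)–O6. Both rings are therefore cut at O9–C13, C7–C11 and O6–C12, which leaves a malonate C3 unit and an acyclic cis-vinyl epoxy alcohol. In the key step the C9 alkoxide adds to diethyl methylenemalonate, the stabilised carbanion opens the C7–C6 epoxide at C7 with inversion, and the freed C6 alkoxide lactonises. This builds two rings and sets C7 in one operation from a precursor that contains no ring of the target. The surplus ester is then removed, and the nine-membered lactone is closed last by ring-closing metathesis.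

Key step: step 7

Remark: locants used for all compounds are C1/C2 acetyl C=O/CH3; C3 nine-ring lactone C=O; C4 =C(CH3); C5 =CH; C6 CH–O of the γ-lactone; C7 and C11 ring-fusion CH; C8 CH–O(angelate); C9 CH–O of the tetrahydropyran; C10 quaternary C–O; C12 γ-lactone C=O; C13 OCH2. 1,3-Dithiane-2-carbaldehyde is made in step 1 and not assumed to be purchasable. Ipc = isopinocampheyl.

Step 1
Reactants: 1 ethyl 1,3-dithiane-2-carboxylate
Product: 2 1,3-dithiane-2-carbaldehyde
Conditions: i-Bu2AlH (1.05 equiv), CH2Cl2, −78 °C; aq. potassium sodium tartrate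
Reagents that add atoms: none
Why: Partial ester reduction with i-Bu2AlH at low temperature stops at the aluminium hemiacetal, which should release the aldehyde on work-up.

Step 2
Reactants: 2 1,3-dithiane-2-carbaldehyde; 3 hydroxyacetone
Product: 4 (3S,4R)-4-(1,3-dithian-2-yl)-3,4-dihydroxybutan-2-one (anti diol, future C9 and C8)
Conditions: L-proline (30 mol %), DMSO/3 (4:1), rt
Reagents that add atoms: none
Why: Proline-catalysed direct aldol reaction, in which the enamine of 3 forms at the hydroxylated carbon and should add through the carboxylic-acid-organised chair transition state to one face of the α-branched aldehyde, setting C9 and C8 as the anti diol in the absolute sense established for L-proline.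

Step 3
Reactants: 4 anti-diol ketone
Product: 5 (1R,2S,3S)-1-(1,3-dithian-2-yl)-3-methylpent-4-yne-1,2,3-triol
Conditions: HC≡CMgBr (4 equiv), THF, −78 to −20 °C; aq. NH4Cl
Reagents that add atoms: ethynylmagnesium bromide, C#C[Mg]Br
Why: Chelation-controlled Grignard addition, in which the magnesium alkoxide of the α-hydroxyl chelates the ketone and the acetylide should attack the face opposite the C8 chain, setting C10 with C10–O and C9–O syn when the ethynyl group is read as chain end.

Step 4
Reactants: 5 alkynyl triol
Product: 7 C9 triethylsilyl ether of the O8,O10-(4-methoxybenzylidene) acetal of 5, via dioxane alcohol 6 (not isolated)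
Conditions: 4-MeOC6H4CH(OMe)2, camphorsulfonic acid (cat.), CH2Cl2, rt; concentrate; then imidazole, Et3SiCl, DMAP (cat.), DMF, rt
Reagents that add atoms: 4-methoxybenzaldehyde dimethyl acetal, COC(OC)c1ccc(OC)cc1; chlorotriethylsilane, CC[Si](Cl)(CC)CC
Why: Thermodynamic acetalisation of the 1,2,3-triol should favour the six-membered 1,3-dioxane across O8 and O10, a chair with aryl, the C8 substituent and the C10 methyl equatorial and only the slim ethynyl group axial (this equatorial preference sets the acetal centre), which leaves only the C9 hydroxyl for silylation.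

Step 5
Reactants: 7 silylated dioxane dithiane
Product: 8 C7 aldehyde (4-formyl-1,3-dioxane with C9–OSiEt3)
Conditions: MeI, CaCO3, MeCN/H2O (4:1), 45 °C
Reagents that add atoms: water, O
Why: S-Methylation turns the dithiane into a sulfonium leaving group, and buffered hydrolysis should release the aldehyde without touching the acetal, the silyl ether or the alkyne.

Step 6
Reactants: 8 C7 aldehyde
Product: 10 cis-vinyl epoxy alcohol (C7–C6 oxirane bearing the C5 vinyl group; free C9–OH), via syn-chlorohydrin silyl ether 9 (not isolated)
Conditions: allyl chloride, (+)-Ipc2BOMe, LiN(c-C6H11)2, Et2O/THF, −95 °C; BF3·OEt2; 8, −95 °C; NaBO3·4H2O, H2O, rt; crude 9, Bu4NF, THF, 0 °C to rt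
Reagents that add atoms: allyl chloride, C=CCCl
Why: Asymmetric γ-chloroallylboration (Brown-type allylboration) with the (Z)-γ-chloroallyl-BIpc2 reagent made in situ, in which the closed chair transition state gives the syn chlorohydrin and the Ipc groups of this antipode (from (−)-α-pinene) should direct attack to the Re face of the aldehyde (setting C7 and C6), after which fluoride removes the silyl group and, acting as base, closes the chlorohydrin by 3-exo displacement with inversion at C6 to the cis-vinyl epoxide.

Step 7
Reactants: 10 cis-vinyl epoxy alcohol; 11 diethyl methylenemalonate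
Product: 13 C11-ethoxycarbonyl tricyclic lactone (tetrahydropyran trans-fused to the dioxane and cis-fused to the γ-lactone; C6 vinyl), via potassium malonate adduct 12 (not isolated)
Conditions: KN(SiMe3)2 (1.05 equiv), THF, −78 °C; 11 (1.0 equiv, slow addition); 18-crown-6, −78 to 45 °C; aq. NH4Cl
Reagents that add atoms: none
Why: The potassium C9 alkoxide adds to the doubly activated methylene of 11 (oxa-Michael, forming O9–C13) to give the stabilised malonate carbanion 12, which opens the cis-vinyl epoxide intramolecularly at C7 (forming C7–C11), and the C6 alkoxide so released attacks the cis ethyl ester to close the γ-lactone. The closest known reaction types are the classical malonate–epoxide γ-lactone synthesis and oxa-Michael-initiated ring closures of alkoxides onto alkylidene malonates. The tetrahydropyran closes 6-exo-tet through a chair that is trans-fused to the benzylidene-type dioxane (as in 4,6-O-benzylidene pyranosides), and the lactone closes 5-exo-trig. C7 is set by inversion at the epoxide carbon, C6 is carried over with retention from the epoxide, and C11 is quaternary here and is set only in step 8. Attack at C7 and not at the allylic C6 (7-endo) or at the vinyl terminus is secured by ring size; attack of the C9 alkoxide itself on the epoxide (5-endo or 4-exo) is suppressed because the alkoxide is stored as the far less basic malonate anion, so the reversible oxa-Michael addition and the irreversible epoxide opening should funnel the material to 13.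

Step 8
Reactants: 13 C11-ethoxycarbonyl tricyclic lactone
Product: 14 tricyclic lactone with C11–H (cis ring fusion)
Conditions: LiCl, H2O, DMSO, 130 °C
Reagents that add atoms: none
Why: Krapcho dealkoxycarbonylation, in which chloride dealkylates the ethyl ester, loss of CO2 gives the lactone enolate and protonation on the convex face (cis to H7) should give the cis-fused lactone, expected also to be the thermodynamic C11 epimer, so that C11 is set here whichever ester lactonised in step 7.

Step 9
Reactants: 14 tricyclic lactone
Product: 15 C8,C10-diol lactone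
Conditions: AcOH/H2O (4:1), 45 °C
Reagents that add atoms: none
Why: Mild acid hydrolysis of the 4-methoxybenzylidene acetal should free the C8 and C10 hydroxyls while lactone, vinyl group and alkyne stay inert.

Step 10
Reactants: 15 C8,C10-diol lactone
Product: 16 C8 angelate (C10–OH free)
Conditions: angelic acid, 2,4,6-Cl3C6H2COCl, Et3N, toluene, rt; then 15, 80 °C
Reagents that add atoms: angelic acid, C/C=C(/C)C(=O)O
Why: Yamaguchi-type esterification through the mixed anhydride, run without DMAP, should acylate the secondary C8 hydroxyl in preference to the tertiary C10 hydroxyl and keep the Z geometry of the angelate.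

Step 11
Reactants: 16 C8 angelate
Product: 17 C8 angelate C10 methacrylate
Conditions: methacrylic anhydride, DMAP, Et3N, CH2Cl2, 40 °C
Reagents that add atoms: methacrylic anhydride, CC(=C)C(=O)OC(=O)C(C)=C
Why: DMAP-catalysed acylation, in which the tertiary alcohol is propargylic, so the small ethynyl group should leave it accessible to the acylpyridinium ion.

Step 12
Reactants: 17 C8 angelate C10 methacrylate
Product: 18 C10 acetyl compound (α-methacryloyloxy methyl ketone)
Conditions: Ph3PAuNTf2 (5 mol %), 1,4-dioxane/H2O (10:1), rt
Reagents that add atoms: water, O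
Why: Gold-catalysed Markovnikov hydration of the terminal alkyne, assisted by 5-exo attack of the neighbouring ester carbonyl on the gold-activated alkyne and hydrolysis of the dioxolenium intermediate, should give the α-acyloxy methyl ketone and leave the alkenes untouched.

Step 13
Reactants: 18 C10 acetyl compound
Product: 19 CNP0342803.2
Conditions: second-generation Hoveyda–Grubbs catalyst (20 mol %), 1,4-benzoquinone (10 mol %), toluene (1 mM), 100 °C
Reagents that add atoms: none
Why: Ring-closing metathesis between the C6 vinyl group and the methacrylate should close the nine-membered lactone, the ring size allowing only the Z trisubstituted enoate, with the bicyclic core holding the two alkenes close and high dilution disfavouring oligomers.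

Compound list
1 | ethyl 1,3-dithiane-2-carboxylate | CCOC(=O)C1SCCCS1 | starting material
2 | 1,3-dithiane-2-carbaldehyde | O=CC1SCCCS1 | intermediate
3 | hydroxyacetone (1-hydroxypropan-2-one) | CC(=O)CO | starting material
4 | (3S,4R)-4-(1,3-dithian-2-yl)-3,4-dihydroxybutan-2-one | CC(=O)[C@@H](O)[C@@H](O)C1SCCCS1 | intermediate
5 | (1R,2S,3S)-1-(1,3-dithian-2-yl)-3-methylpent-4-yne-1,2,3-triol | C#C[C@](C)(O)[C@@H](O)[C@@H](O)C1SCCCS1 | intermediate
6 | O8,O10-(4-methoxybenzylidene) acetal of 5 (1,3-dioxane, C9–OH free) | C#C[C@]1(C)O[C@@H](c2ccc(OC)cc2)O[C@@H](C3SCCCS3)[C@@H]1O | intermediate (not isolated)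
7 | C9 triethylsilyl ether of 6 | C#C[C@]1(C)O[C@@H](c2ccc(OC)cc2)O[C@@H](C3SCCCS3)[C@@H]1O[Si](CC)(CC)CC | intermediate
8 | C7 aldehyde (4-formyl-1,3-dioxane, C9–OSiEt3) | C#C[C@]1(C)O[C@@H](c2ccc(OC)cc2)O[C@@H](C=O)[C@@H]1O[Si](CC)(CC)CC | intermediate
9 | syn-chlorohydrin silyl ether (C7–OH, C6–Cl, C6 vinyl) | C#C[C@]1(C)O[C@@H](c2ccc(OC)cc2)O[C@@H]([C@H](O)[C@@H](Cl)C=C)[C@@H]1O[Si](CC)(CC)CC | intermediate (not isolated)
10 | cis-vinyl epoxy alcohol (C7–C6 oxirane, C9–OH free) | C#C[C@]1(C)O[C@@H](c2ccc(OC)cc2)O[C@@H]([C@@H]3O[C@@H]3C=C)[C@@H]1O | intermediate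
11 | diethyl methylenemalonate (diethyl 2-methylidenepropanedioate) | C=C(C(=O)OCC)C(=O)OCC | starting material
12 | potassium salt of the diethyl 2-(C9-alkoxymethyl)malonate adduct | C#C[C@]1(C)O[C@@H](c2ccc(OC)cc2)O[C@@H]([C@@H]3O[C@@H]3C=C)[C@@H]1OC[C-](C(=O)OCC)C(=O)OCC.[K+] | intermediate (not isolated)
13 | C11-ethoxycarbonyl tricyclic lactone | C#C[C@]1(C)O[C@@H](c2ccc(OC)cc2)O[C@@H]3[C@@H]1OC[C@]4(C(=O)OCC)[C@H]3[C@@H](C=C)OC4=O | intermediate
14 | tricyclic lactone with C11–H (cis-fused) | C#C[C@]1(C)O[C@@H](c2ccc(OC)cc2)O[C@@H]3[C@@H]1OC[C@@H]4[C@H]3[C@@H](C=C)OC4=O | intermediate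
15 | C8,C10-diol lactone | O[C@H]1[C@@H]2[C@@H](C=C)OC(=O)[C@@H]2CO[C@@H]1[C@@](C)(O)C#C | intermediate
16 | C8 angelate | C/C=C(/C)C(=O)O[C@H]1[C@@H]2[C@@H](C=C)OC(=O)[C@@H]2CO[C@@H]1[C@@](C)(O)C#C | intermediate
17 | C8 angelate C10 methacrylate | C/C=C(/C)C(=O)O[C@H]1[C@@H]2[C@@H](C=C)OC(=O)[C@@H]2CO[C@@H]1[C@@](C)(OC(=O)C(C)=C)C#C | intermediate
18 | C10 acetyl compound (α-methacryloyloxy methyl ketone) | C/C=C(/C)C(=O)O[C@H]1[C@@H]2[C@@H](C=C)OC(=O)[C@@H]2CO[C@@H]1[C@@](C)(OC(=O)C(C)=C)C(C)=O | intermediate
19 | CNP0342803.2 | C/C=C(/C)C(=O)O[C@H]1[C@@H]2[C@H]3/C=C(/C)C(=O)O[C@@](C)(C(C)=O)[C@H]1OC[C@H]2C(=O)O3 | target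

Total step count: 13. Longest linear sequence: 13 steps (1 to 19).

Steps most likely to fail

Step 7. Anionic oligomerisation of the methylenemalonate may compete with the clean one-to-one oxa-Michael addition, and the stabilised carbanion may open the epoxide too slowly, so that material is lost through attack of the alkoxide on the epoxide. The fallback separates the two bond formations and uses a nitrile-stabilised anion. It sets out from 10: cyanoethylation with acrylonitrile and catalytic KOt-Bu in THF should give the 2-cyanoethyl ether F1. KN(SiMe3)2 in toluene/THF (Stork epoxynitrile cyclisation, 6-exo at C7) should then close the tetrahydropyran. The C6 alkoxide adds to the cis nitrile to give the iminolactone F2, and the trans nitrile can epimerise through its anion. Buffered aqueous hydrolysis (NH4Cl, AcOH, THF/H2O) converts F2 into the lactone, and the route is rejoined at 14.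

Step 13. Intermolecular metathesis at the vinyl group may outrun closure of the strained nine-membered ring, and the electron-poor 1,1-disubstituted methacrylate may not engage the ruthenium carbene. The fallback closes the ring by olefination and sets out from 16. Acylation of the C10 hydroxyl with 2-(diethoxyphosphoryl)propanoic acid (DCC, DMAP) should give the phosphonate ester F3. Lemieux–Johnson cleavage (OsO4 cat., NaIO4, 2,6-lutidine) of the monosubstituted vinyl group should give the C5 aldehyde F4. Intramolecular Horner–Wadsworth–Emmons reaction (LiCl, DBU, MeCN, high dilution) should close the nine-membered lactone with the ring-enforced Z enoate to give the ethynyl macrocycle F5. The alkyne is kept until this point so that no ketone competes for the phosphonate anion. Hydration with Ph3PAuNTf2 in wet dioxane then rejoins the route at 19.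

Step 11. Acylation of the hindered tertiary alcohol may stall, or the forcing conditions may cause migration or isomerisation of the angelate. The fallback activates the alcohol as its alkoxide before the angelate is present and sets out from 15. Selective silylation of the secondary hydroxyl (Et3SiOTf, 2,6-lutidine, −78 °C) should give the C8 silyl ether F6. Deprotonation of the tertiary hydroxyl with LiN(SiMe3)2 at −78 °C and trapping with methacryloyl chloride should give the C10 methacrylate F7. HF·pyridine should give the C8 alcohol F8. Yamaguchi-type angeloylation as in step 10 rejoins the route at 17.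

Further compounds
F1 | step 7 | 2-cyanoethyl ether of 10 | C#C[C@]1(C)O[C@@H](c2ccc(OC)cc2)O[C@@H]([C@@H]3O[C@@H]3C=C)[C@@H]1OCCC#N
F2 | step 7 | tricyclic iminolactone (C12=NH analogue of 14) | C#C[C@]1(C)O[C@@H](c2ccc(OC)cc2)O[C@@H]3[C@@H]1OC[C@@H]4[C@H]3[C@@H](C=C)OC4=N
F3 | step 13 | C10 2-(diethoxyphosphoryl)propanoate of 16 | C/C=C(/C)C(=O)O[C@H]1[C@@H]2[C@@H](C=C)OC(=O)[C@@H]2CO[C@@H]1[C@@](C)(OC(=O)C(C)P(=O)(OCC)OCC)C#C
F4 | step 13 | C5 aldehyde from F3 | C/C=C(/C)C(=O)O[C@H]1[C@@H]2[C@@H](C=O)OC(=O)[C@@H]2CO[C@@H]1[C@@](C)(OC(=O)C(C)P(=O)(OCC)OCC)C#C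
F5 | step 13 | nine-membered lactone with C10 ethynyl in place of acetyl | C/C=C(/C)C(=O)O[C@H]1[C@@H]2[C@H]3/C=C(/C)C(=O)O[C@@](C)(C#C)[C@H]1OC[C@H]2C(=O)O3
F6 | step 11 | C8 triethylsilyl ether of 15 | CC[Si](CC)(CC)O[C@H]1[C@@H]2[C@@H](C=C)OC(=O)[C@@H]2CO[C@@H]1[C@@](C)(O)C#C
F7 | step 11 | C8 triethylsilyl ether C10 methacrylate | CC[Si](CC)(CC)O[C@H]1[C@@H]2[C@@H](C=C)OC(=O)[C@@H]2CO[C@@H]1[C@@](C)(OC(=O)C(C)=C)C#C
F8 | step 11 | C8 alcohol C10 methacrylate | O[C@H]1[C@@H]2[C@@H](C=C)OC(=O)[C@@H]2CO[C@@H]1[C@@](C)(OC(=O)C(C)=C)C#C
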